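X is the substrate of this flask and E the reagent; Q is formed on the way, and Z and G are the products.

| flask | X | E | remark | time |
|---|---|---|---|---|
| violet | 1 M | 0.29 M | run made earlier |  |
| blue | 1 M | 0.76 M | run made earlier |  |
| beta | 1.0 M | 0.500 M |  | 2.5 h |
| delta | 1.0 M | 1.00 M |  | 2.5 h |

| run | time / min | X / % | Z / % | Q / % | G / % |
|---|---|---|---|---|---|
| violet | 8.00 | 84.4 | 3.3 | 0.7 | 11.4 |
| violet | 20.0 | 70.7 | 4.6 | 0.5 | 23.4 |
| violet | 40.0 | 70.9 | 5.4 | 0 | 24.6 |
| violet | 60.0 | 70.0 | 4.6 | 0.8 | 24.6 |
| violet | 80.0 | 70.3 | 5.1 | 0 | 24.3 |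
| violet | 120 | 68.0 | 6.0 | 0 | 24.4 |
| blue | 8.00 | 82.8 | 7.0 | 0 | 8.9 |
| blue | 20.0 | 64.2 | 14.7 | 0 | 19.8 |
| blue | 40.0 | 42.2 | 22.3 | 0 | 36.4 |
| blue | 60.0 | 27.4 | 24.1 | 0.1 | 47.7 |
| blue | 80.0 | 23.3 | 23.2 | 0.2 | 52.1 |
| blue | 120 | 22.9 | 23.9 | 0.3 | 52.7 |

(scatter of a reading: 0.5 percentage points)

- what was read earlier has a scatter of 0.5 percentage points, one standard deviation

- which of these there is most of at the end, counted by the X in it, beta (Q / X / Z / G)
- which of these there is most of at the end, counted by the X in it, delta (Q / X / Z / G)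
- final amount of the leader among these, as a percentage of the X charged, in beta
- final amount of the leader among these, as a percentage of the X charged, in delta

You can read the runs as a ladder of time scales, fastest first.

1. Q. At 8.00 min it reads 0.7% in violet and 0% in blue, close to the scatter of 0.5 percentage points. So treat Q as a fast mode whose store is lost in the scatter.

2. X. At that time X reads 84.4% in violet and 82.8% in blue, although blue holds 2.62 times the E. So the fall of X looks first-order, with E out of it. Blue's reading at 40.0 min gives a time constant of 46.4 min.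

3. The split. Violet stops near 70.3% of X and blue near 22.9%, so each X lost costs about one E. Now divide the rate of Z by the rate of G, and time drops out: Z made per G made = a × E. Here a is the selectivity factor, the Z-to-G ratio per unit of E present. Blue up to 40.0 min, with a mean E of 0.467 M, gives the reading a = 1.31 M⁻¹. Integrated, G formed = ln((1 + a × E charged)/(1 + a × E left))/a.

4. Beta. E is the limiting reagent: I reckon its 0.500 M used after about 32.1 min, sooner than the 2.5 h asked. I reckon X at 50.0%, G at 38.4% and Z at 11.6%.

5. Delta. I reckon X and E falling together to 3.93% of their charges. I reckon G at 60.0% and Z at 36.1%.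

6. Slowest. Violet's X still drifts from 70.9% to 68.0% between 40.0 min and 120 min, so I expect beta's X slightly under 50.0%.

The forecast, reasoning that “each X uses one E”, gave X at 50% for beta, as I do, and G at 56% for delta, a little under my 60.0%.

    2 X → J (k = 2.47 × 10⁻⁶ M⁻¹ s⁻¹)
    Q ⇌ D (K = 0.850, k = 5.27 s⁻¹)
    E + Q → Z (k = 6.45 M⁻¹ s⁻¹)
    X ⇌ Q (K = 4.50 × 10⁻⁴, k = 4.07 × 10⁻⁴ s⁻¹)
    E + D → G (k = 179 M⁻¹ s⁻¹)

Beta ended with X leading at 48.6%, and delta with G leading at 58.9%. J, a product absent from the readings, holds 1.35% of the X in beta, less than the 11 points by which X leads G there. A neighbour of beta, charged with 0.40 M of X, ended with 23.6% of its E free. With that, a gives G at 68.7% of the X in that neighbour, and the neighbour holds 67.9%.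

The runs were computed with constants of no real substance; noise was put on by code.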